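**Retrosynthetic overview**

- The strategy rests on ring A (the phloroglucinol ring). Its oxygens on C2', C4' and C6' are each ortho or para to C1', which carries the C1 ketone, so the acyl group can activate all three carbons for displacement of fluoride by an alkoxide.
- Disconnection 1: the four O–benzyl bonds (global hydrogenolysis). Disconnection 2 (key): the three C–O bonds of ring A, leading back to a 2,4,6-trifluorophenyl ketone and three equivalents of benzyl alcohol.
- Disconnection 3: the C1–C1' bond, to 2,4,6-trifluorophenyllithium (from 1,3,5-trifluorobenzene) and a Weinreb amide. Disconnection 4: the C11–aryl bond to ring B, by B-alkyl Suzuki–Miyaura coupling of methyl undec-10-enoate with 1-(benzyloxy)-2-bromobenzene.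
- No ring is formed: ring A comes from 1,3,5-trifluorobenzene and ring B from the bromoarene. The target has no stereocentre.

Key step: step 4

Remark: methyl undec-10-enoate is taken as the purchased ester of undec-10-enoic acid, because an ester is inert to 9-BBN at room temperature whereas a free acid or a Weinreb amide could consume the borane.

**Route**

Step 1
Reactants: 1 methyl undec-10-enoate; 2 1-(benzyloxy)-2-bromobenzene
Product: 4 methyl 11-[2-(benzyloxy)phenyl]undecanoate, via B-alkyl-9-BBN borane 3 (not isolated)
Conditions: 1, 9-BBN (0.5 M in THF), THF, 0 °C to rt; then 2, PdCl2(dppf) (5 mol%), aq K3PO4, DMF, 60 °C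
Reagents that add atoms: none
Why: Anti-Markovnikov hydroboration of the terminal alkene with 9-BBN places boron on C11 without touching the ester, and the B-alkyl borane then undergoes B-alkyl Suzuki–Miyaura coupling (oxidative addition of the aryl bromide to zerovalent palladium, base-assisted transmetalation, reductive elimination) to form the C11–aryl bond.

Step 2
Reactants: 4 methyl 11-[2-(benzyloxy)phenyl]undecanoate
Product: 6 11-[2-(benzyloxy)phenyl]-N-methoxy-N-methylundecanamide, via chloromagnesium N-methoxy-N-methylamide 5 (not isolated)
Conditions: MeNH(OMe)·HCl, iPrMgCl, THF, −20 to 0 °C; aq NH4Cl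
Reagents that add atoms: N,O-dimethylhydroxylamine hydrochloride, CNOC.Cl
Why: Weinreb amide formation by aminolysis of an unhindered methyl ester with the magnesium amide made in the flask, a standard acyl substitution that the aryl benzyl ether tolerates.

Step 3
Reactants: 7 1,3,5-trifluorobenzene; 6 11-[2-(benzyloxy)phenyl]-N-methoxy-N-methylundecanamide
Product: 10 11-[2-(benzyloxy)phenyl]-1-(2,4,6-trifluorophenyl)undecan-1-one, via 2,4,6-trifluorophenyllithium 8 (not isolated), via lithium hemiaminal alkoxide 9 (not isolated)
Conditions: 7 (slight excess over n-BuLi), n-BuLi, THF, −78 °C; then 6, −78 to −40 °C; 1 M HCl quench at −40 °C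
Reagents that add atoms: none
Why: Deprotonation of the C–H flanked by two fluorines gives the aryllithium, and the Weinreb ketone synthesis stops at the chelated tetrahedral adduct 9 until acidic work-up, so no over-addition should occur, while staying at or below −40 °C should suppress loss of LiF to an aryne.

Step 4
Reactants: 10 11-[2-(benzyloxy)phenyl]-1-(2,4,6-trifluorophenyl)undecan-1-one; 11 benzyl alcohol
Product: 15 11-[2-(benzyloxy)phenyl]-1-[2,4,6-tris(benzyloxy)phenyl]undecan-1-one, via sodium benzyloxide 12 (not isolated), via 4-benzyloxy-2,6-difluorophenyl ketone 13 (not isolated), via 2,4-bis(benzyloxy)-6-fluorophenyl ketone 14 (not isolated)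
Conditions: 11 (6 equiv, of which three are incorporated), NaH (4.5 equiv), THF, 0 °C to rt; then 10, DMSO, 85 °C
Reagents that add atoms: benzyl alcohol (the second and third equivalents that end up in the product), OCc1ccccc1.OCc1ccccc1
Why: This is a threefold nucleophilic aromatic substitution by addition–elimination that consumes three equivalents of benzyloxide 12, one per fluoride: each adds to a fluorine-bearing carbon of ring A to give a Meisenheimer anion whose charge is delocalised onto the C1 carbonyl and stabilised inductively by the remaining fluorines, and loss of fluoride restores the arene, probably first at C4' (13) and then at C2' and C6' (14, then 15), the order being immaterial because all three positions end as benzyl ethers. The closest known reaction type is the displacement of fluoride ortho and para to a ketone, nitrile or ester by alkoxides in dipolar aprotic solvents. No ring is closed and no stereocentre is formed. The selectivity needed is exhaustive substitution at C2', C4' and C6' without addition to or condensation at the ketone: every fluoride is ortho or para to the acyl group, so none is left unactivated, and the two ortho substituents shield the carbonyl from 1,2-addition and aldol reaction. Reversible enolisation of the C2 methylene is the main brake on the rate, so benzyl alcohol is kept in excess over NaH to temper the basicity and the substitution drains the keto form; the benzyl ether on ring B is inert here.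

Step 5
Reactants: 15 11-[2-(benzyloxy)phenyl]-1-[2,4,6-tris(benzyloxy)phenyl]undecan-1-one
Product: 16 11-(2-hydroxyphenyl)-1-(2,4,6-trihydroxyphenyl)undecan-1-one
Conditions: H2 (1 atm), Pd/C (10 wt%), EtOAc/MeOH, rt
Reagents that add atoms: none
Why: Catalytic hydrogenolysis should cleave all four benzylic C–O bonds, while the aryl ketone, conjugated with and hydrogen-bonded to the ortho phenols as they are freed, should resist reduction under these mild conditions.

**Compound list**

1 | methyl undec-10-enoate | C=CCCCCCCCCC(=O)OC | starting material
2 | 1-(benzyloxy)-2-bromobenzene | Brc1ccccc1OCc1ccccc1 | starting material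
3 | methyl 11-(9-borabicyclo[3.3.1]nonan-9-yl)undecanoate | COC(=O)CCCCCCCCCCB1C2CCCC1CCC2 | intermediate
4 | methyl 11-[2-(benzyloxy)phenyl]undecanoate | COC(=O)CCCCCCCCCCc1ccccc1OCc1ccccc1 | intermediate
5 | chloromagnesium N-methoxy-N-methylamide | CON(C)[Mg]Cl | intermediate
6 | 11-[2-(benzyloxy)phenyl]-N-methoxy-N-methylundecanamide | CON(C)C(=O)CCCCCCCCCCc1ccccc1OCc1ccccc1 | intermediate
7 | 1,3,5-trifluorobenzene | Fc1cc(F)cc(F)c1 | starting material
8 | 2,4,6-trifluorophenyllithium | [Li]c1c(F)cc(F)cc1F | intermediate
9 | lithium 11-[2-(benzyloxy)phenyl]-1-[methoxy(methyl)amino]-1-(2,4,6-trifluorophenyl)undecan-1-olate (racemic tetrahedral adduct) | CON(C)C(O[Li])(CCCCCCCCCCc1ccccc1OCc1ccccc1)c1c(F)cc(F)cc1F | intermediate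
10 | 11-[2-(benzyloxy)phenyl]-1-(2,4,6-trifluorophenyl)undecan-1-one | O=C(CCCCCCCCCCc1ccccc1OCc1ccccc1)c1c(F)cc(F)cc1F | intermediate
11 | benzyl alcohol | OCc1ccccc1 | starting material
12 | sodium benzyloxide | [Na+].[O-]Cc1ccccc1 | intermediate
13 | 1-[4-(benzyloxy)-2,6-difluorophenyl]-11-[2-(benzyloxy)phenyl]undecan-1-one | O=C(CCCCCCCCCCc1ccccc1OCc1ccccc1)c1c(F)cc(OCc2ccccc2)cc1F | intermediate
14 | 1-[2,4-bis(benzyloxy)-6-fluorophenyl]-11-[2-(benzyloxy)phenyl]undecan-1-one | O=C(CCCCCCCCCCc1ccccc1OCc1ccccc1)c1c(F)cc(OCc2ccccc2)cc1OCc1ccccc1 | intermediate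
15 | 11-[2-(benzyloxy)phenyl]-1-[2,4,6-tris(benzyloxy)phenyl]undecan-1-one | O=C(CCCCCCCCCCc1ccccc1OCc1ccccc1)c1c(OCc2ccccc2)cc(OCc2ccccc2)cc1OCc1ccccc1 | intermediate
16 | 11-(2-hydroxyphenyl)-1-(2,4,6-trihydroxyphenyl)undecan-1-one (CNP0295227.0; no stereocentre) | O=C(CCCCCCCCCCc1ccccc1O)c1c(O)cc(O)cc1O | target

**Step count**

Total steps: 5. Longest linear sequence: 5 steps (1 → 4 → 6 → 10 → 15 → 16).

**Steps most likely to fail**

1. Step 4 (key step). The substitution may stall after the first or second displacement, because each benzyloxy group and the enolate formed at the C2 methylene make ring A less electrophilic; the enolate may also undergo aldol-type self-condensation in the hot basic medium. The fallback sets out from Weinreb amide 6 and returns at 15, placing the ring A oxygens before the C1–C1' bond is made. Purchased 1,3,5-tris(benzyloxy)benzene would be monobrominated (NBS, CH2Cl2, 0 °C) to 2-bromo-1,3,5-tris(benzyloxy)benzene F1. Bromine–lithium exchange (n-BuLi, THF, −78 °C) should give 2,4,6-tris(benzyloxy)phenyllithium F2. Addition of F2 to 6 should give the lithium hemiaminal alkoxide F3, which releases 15 on quenching with 1 M HCl.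

2. Step 3. The stabilised, doubly ortho-fluorinated aryllithium may add too slowly to the Weinreb amide at the temperatures it tolerates; warming would cause loss of LiF to an aryne, and the C2 methylene of the amide may be deprotonated instead. The fallback sets out from 6 and returns at 10, using a more electrophilic acceptor. Reduction of 6 (i-Bu2AlH, THF, −78 °C) should give 11-[2-(benzyloxy)phenyl]undecanal F4. Addition of 8 at −78 °C should give racemic 11-[2-(benzyloxy)phenyl]-1-(2,4,6-trifluorophenyl)undecan-1-ol F5, whose stereocentre is removed on oxidation with Dess–Martin periodinane (CH2Cl2, rt) to 10.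

3. Step 1. Transmetalation of the B-alkyl borane to the arylpalladium bromide derived from the electron-rich, ortho-substituted bromide may be incomplete, leading to protodeboronation or β-hydride elimination of the alkyl group. The fallback sets out from 1 and 2 and returns at 4, replacing the organoboron route by a coupling of two electrophiles. Radical anti-Markovnikov addition of HBr to 1 (HBr, dibenzoyl peroxide, hexane, 0 °C) should give methyl 11-bromoundecanoate F6. Nickel-catalysed reductive cross-electrophile coupling of F6 with 2 (NiBr2(dme), 4,4'-di-tert-butyl-2,2'-bipyridine, Zn, DMA, 60 °C) should give 4.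

**Further compounds**

F1 | step 4 | 2-bromo-1,3,5-tris(benzyloxy)benzene | Brc1c(OCc2ccccc2)cc(OCc2ccccc2)cc1OCc1ccccc1
F2 | step 4 | 2,4,6-tris(benzyloxy)phenyllithium | [Li]c1c(OCc2ccccc2)cc(OCc2ccccc2)cc1OCc1ccccc1
F3 | step 4 | lithium 11-[2-(benzyloxy)phenyl]-1-[methoxy(methyl)amino]-1-[2,4,6-tris(benzyloxy)phenyl]undecan-1-olate (racemic lithium hemiaminal alkoxide) | CON(C)C(O[Li])(CCCCCCCCCCc1ccccc1OCc1ccccc1)c1c(OCc2ccccc2)cc(OCc2ccccc2)cc1OCc1ccccc1
F4 | step 3 | 11-[2-(benzyloxy)phenyl]undecanal | O=CCCCCCCCCCCc1ccccc1OCc1ccccc1
F5 | step 3 | 11-[2-(benzyloxy)phenyl]-1-(2,4,6-trifluorophenyl)undecan-1-ol (racemic) | OC(CCCCCCCCCCc1ccccc1OCc1ccccc1)c1c(F)cc(F)cc1F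
F6 | step 1 | methyl 11-bromoundecanoate | COC(=O)CCCCCCCCCCBr
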